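**Plan**

- Locants for the diaryl ether and depsidone compounds: ring A carbons are 1 (C–CH3), 2 (C–H), 3 (C–OH), 4 (C–CHO), 5 (C–O ether) and 6 (C–C(=O) of the seven-membered lactone); ring B carbons carry primes, 1′ (C–O of that lactone), 2′ (C–CH2OH), 3′ (C–OH), 4′ (C–C(=O) of the phthalide), 5′ (C–CH(OH), the lactol carbon) and 6′ (C–O ether). Monocyclic benzoates keep their ordinary benzoate locants.
- Cuts: the lactol goes back to an ortho-formyl acid and, by adding one carbon, to an isocoumarin. The isocoumarin is cut at the bond from carbon 5′ to the pyranone CH and at the carboxyl O–CH bond, giving a ring B acid with 5′–H plus vinylene carbonate. The depsidone is cut at the lactone O–C(=O) bond and at the ether bond from oxygen to carbon 6′.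
- Forward: a ring A phenol and a ring B aryliodonium salt give the diaryl ether, then the seven-membered lactone closes. The six-membered pyranone is annulated onto ring B and cut down to the five-membered lactol, and the protecting groups are removed last.
- Enabling feature: the lactol carbon sits on carbon 5′, between carbon 4′ (carboxyl carbon) and carbon 6′ (ether oxygen). In the acid precursor 5′–H is the only hydrogen ortho to the carboxyl group, because the other ortho carbon, 3′, carries oxygen.
- Stereochemistry: the lactol carbon is the only stereocentre. It forms as a racemate and is set in the last step by crystallization-induced dynamic resolution with a chiral diol host.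

Key step: step 13

Assumption: the lactol carbon is a hemiacetal that equilibrates with the open formyl acid in solution, so the (S)-form is taken to be wanted as the crystalline solid, in which the configuration is fixed.

**Route**

Step 1
Reactants: 1 orsellinic acid (2,4-dihydroxy-6-methylbenzoic acid)
Product: 2 allyl 2,4-dihydroxy-6-methylbenzoate
Conditions: allyl bromide, KHCO3, DMF, rt
Reagents that add atoms: allyl bromide, C=CCBr
Why: Carboxylate O-alkylation (SN2); hydrogencarbonate deprotonates only the carboxylic acid, so the phenols stay free, and room temperature avoids loss of CO2 from the acid.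

Step 2
Reactants: 2 allyl 2,4-dihydroxy-6-methylbenzoate
Product: 3 allyl 2-hydroxy-4-methoxy-6-methylbenzoate
Conditions: MeI (1.1 equiv), K2CO3, acetone, 40 °C
Reagents that add atoms: iodomethane, CI
Why: Williamson ether synthesis; the 2-hydroxyl is locked in a hydrogen bond to the ester carbonyl, so one equivalent of MeI should methylate only the 4-hydroxyl.

Step 3
Reactants: 3 allyl 2-hydroxy-4-methoxy-6-methylbenzoate
Product: 5 allyl 3-formyl-2-hydroxy-4-methoxy-6-methylbenzoate, via hydroxymethyl phenol 4 (not isolated)
Conditions: MgCl2, Et3N, (CH2O)n, THF, reflux; aq. HCl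
Reagents that add atoms: formaldehyde (as paraformaldehyde), C=O
Why: Casnati–Skattebøl ortho-formylation; the chloromagnesium phenoxide delivers formaldehyde to the only free ortho carbon (carbon 3 of the benzoate), and a second formaldehyde takes up hydride from the hydroxymethyl intermediate, so carbon 5 should stay untouched.

Step 4
Reactants: 6 methyl 2,4-dihydroxy-3-methylbenzoate
Product: 7 methyl 2-hydroxy-3-methyl-4-(pivaloyloxy)benzoate
Conditions: PivCl (1.05 equiv), Et3N, CH2Cl2, 0 °C
Reagents that add atoms: pivaloyl chloride, CC(C)(C)C(Cl)=O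
Why: Chemoselective acylation; the 4-hydroxyl is the free, more acidic phenol while the 2-hydroxyl is chelated to the ester, and pivalate is chosen because it should survive the later carbonate and radical steps.

Step 5
Reactants: 7 methyl 2-hydroxy-3-methyl-4-(pivaloyloxy)benzoate
Product: 8 methyl 2-hydroxy-5-iodo-3-methyl-4-(pivaloyloxy)benzoate
Conditions: NIS, TFA (cat.), MeCN, rt
Reagents that add atoms: N-iodosuccinimide, O=C1CCC(=O)N1I
Why: Electrophilic aromatic iodination; carbon 5 of the benzoate is para to the free phenol and ortho to the acyloxy group, whereas carbon 6 is meta to both oxygens, so a single iodide is expected.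

Step 6
Reactants: 8 methyl 2-hydroxy-5-iodo-3-methyl-4-(pivaloyloxy)benzoate
Product: 9 methyl 5-iodo-2-methoxy-3-methyl-4-(pivaloyloxy)benzoate
Conditions: MeI, K2CO3, DMF, 40 °C
Reagents that add atoms: iodomethane, CI
Why: Williamson ether synthesis on the chelated phenol in a dipolar solvent; the hindered pivalate should not be cleaved by anhydrous K2CO3.

Step 7
Reactants: 9 methyl 5-iodo-2-methoxy-3-methyl-4-(pivaloyloxy)benzoate
Product: 10 methyl 3-(bromomethyl)-5-iodo-2-methoxy-4-(pivaloyloxy)benzoate
Conditions: NBS (1.05 equiv), AIBN (cat.), PhCF3, 85 °C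
Reagents that add atoms: N-bromosuccinimide, O=C1CCC(=O)N1Br
Why: Wohl–Ziegler radical bromination of the only benzylic methyl; the lone ring hydrogen is meta to both oxygens and ortho to the ester, so ionic ring bromination is not expected, and neither the methyl ether nor the pivalate offers a weak C–H bond.

Step 8
Reactants: 10 methyl 3-(bromomethyl)-5-iodo-2-methoxy-4-(pivaloyloxy)benzoate
Product: 11 methyl 3-(acetoxymethyl)-5-iodo-2-methoxy-4-(pivaloyloxy)benzoate
Conditions: KOAc, DMF, rt
Reagents that add atoms: potassium acetate, CC(=O)[O-].[K+]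
Why: SN2 displacement of the benzylic bromide by acetate.

Step 9
Reactants: 11 methyl 3-(acetoxymethyl)-5-iodo-2-methoxy-4-(pivaloyloxy)benzoate
Product: 13 [3-(acetoxymethyl)-4-methoxy-5-(methoxycarbonyl)-2-(pivaloyloxy)phenyl](2,4,6-trimethoxyphenyl)iodonium acetate, via diacetoxyiodo arene 12 (not isolated)
Conditions: mCPBA, AcOH, 40 °C; evaporate; 1,3,5-trimethoxybenzene, CF3CH2OH, rt
Reagents that add atoms: acetic acid, CC(=O)O; 1,3,5-trimethoxybenzene, COc1cc(OC)cc(OC)c1
Why: Peracid oxidation of the aryl iodide to the diacetoxy-λ3-iodane (trivalent iodine), then electrophilic substitution of 1,3,5-trimethoxybenzene at iodine in the fluoroalcohol, a known acid-free way to aryl(trimethoxyphenyl)iodonium acetates that should spare the benzylic acetate.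

Step 10
Reactants: 5 allyl 3-formyl-2-hydroxy-4-methoxy-6-methylbenzoate; 13 the ring B aryl(2,4,6-trimethoxyphenyl)iodonium acetate
Product: 14 allyl 2-[3-(acetoxymethyl)-4-methoxy-5-(methoxycarbonyl)-2-(pivaloyloxy)phenoxy]-3-formyl-4-methoxy-6-methylbenzoate
Conditions: K2CO3, MeCN, 60 °C
Reagents that add atoms: none
Why: Metal-free O-arylation with a diaryliodonium salt; the phenoxide exchanges for acetate on trivalent iodine and ligand coupling transfers the less electron-rich ring B aryl group while the trimethoxyphenyl group stays on iodine, a reaction type that accepts acidic, doubly ortho-substituted phenols.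

Step 11
Reactants: 14 the diaryl ether allyl ester
Product: 16 2-[5-carboxy-2-hydroxy-3-(hydroxymethyl)-4-methoxyphenoxy]-3-formyl-4-methoxy-6-methylbenzoic acid, via ring A monoacid 15 (not isolated)
Conditions: Pd(PPh3)4 (5 mol %), HCO2H, Et3N, THF, rt; then LiOH, H2O, 0 °C to rt; 1 M HCl
Reagents that add atoms: lithium hydroxide, [Li+].[OH-]
Why: Tsuji–Trost deallylation (zerovalent palladium, formate as hydride donor) frees the doubly ortho-substituted ring A acid without attack at its shielded carbonyl, and saponification in the same flask removes the acetate, the pivalate and the ring B methyl ester; water is the only nucleophile present, and the low temperature is meant to keep the ring B phenoxide from a Smiles-type aryl shift.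

Step 12
Reactants: 16 the hydroxy diacid
Product: 18 depsidone 4′-carboxylic acid (3-OMe; 4-CHO; 2′-CH2OAc; 3′-OMe; 5′–H), via acetic mixed anhydride 17 (not isolated)
Conditions: Ac2O, 90 °C; then THF/H2O, rt
Reagents that add atoms: acetic anhydride, CC(=O)OC(C)=O
Why: Classical depsidone lactonization through mixed anhydrides; the only phenol (on carbon 1′) is acylated intramolecularly by the ring A carboxyl group to close the seven-membered lactone, the primary alcohol is acetylated at the same time, and the ring B mixed anhydride, which has no hydroxyl within reach, is hydrolysed back to the acid by water.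

Step 13
Reactants: 18 depsidone 4′-carboxylic acid; 19 vinylene carbonate
Product: 20 isocoumarin-fused depsidone (pyranone ring running from carbon 4′ through C(=O)–O–CH=CH to carbon 5′)
Conditions: [Cp*Rh(MeCN)3](SbF6)2 (5 mol %), vinylene carbonate (3 equiv), diglyme, 110 °C
Reagents that add atoms: none
Why: Carboxylate-assisted concerted metalation–deprotonation by the cationic Cp*Rh fragment (trivalent rhodium) at carbon 5′ gives a five-membered rhodacycle, the Rh–C bond adds across the C=C bond of vinylene carbonate to a seven-membered rhodacycle, and C–O reductive elimination followed by oxidative addition of the resulting monovalent rhodium into the carbonate C–O bond and β-oxygen elimination expels carbonate (CO2 plus water) and returns the trivalent catalyst, so vinylene carbonate acts as acetylene equivalent and internal oxidant. The closest known reaction type is the Cp*Rh-catalysed C–H/O–H annulation of benzoic acids with vinylene carbonate or alkynes to isocoumarins. The one new ring, the six-membered pyranone, closes by a formal [4+2] annulation: the bond from carbon 5′ to the new CH by migratory insertion and the O–C bond by reductive elimination from the seven-membered rhodacycle. No stereocentre is formed. The step needs site selectivity for carbon 5′, which the substrate secures because 5′–H is the only C–H ortho to the carboxylate (carbon 3′ carries methoxy), the single ring A hydrogen (on carbon 2) has no coordinating neighbour, and the lactone and acetate carbonyls are far weaker directing groups than carboxylate; the ether oxygen on carbon 6′ is tied back in the seven-membered ring and should crowd carbon 5′ little.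

Step 14
Reactants: 20 isocoumarin-fused depsidone
Product: 24 racemic hydroxyphthalide (lactol) bearing 3-OMe; 3′-OMe; 2′-CH2OAc, via ozonide 21 (not isolated), via formic mixed anhydride 22 (not isolated), via open formyl acid 23 (not isolated)
Conditions: O3, CH2Cl2, −78 °C; Me2S, −78 °C to rt; THF/H2O, rt
Reagents that add atoms: ozone, [O-][O+]=O
Why: Ozonolysis of the enol-ester C=C bond, the only non-aromatic alkene; reduction of the ozonide gives the aldehyde on carbon 5′ and a formic mixed anhydride on carbon 4′, water cleaves the latter, and the ortho-formyl acid closes (5-exo-trig) to the hydroxyphthalide, whose hemiacetal centre forms without control as a racemate.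

Step 15
Reactants: 24 racemic protected lactol
Product: 25 racemic lactol with free phenols on carbons 3 and 3′ and 2′-CH2OAc
Conditions: BCl3, CH2Cl2, −78 to 0 °C; H2O
Reagents that add atoms: none
Why: Chelation-assisted ether cleavage by BCl3; both methoxy groups sit ortho to a carbonyl group (ring A formyl, ring B phthalide carbonyl) and should be cleaved at low temperature, where the depsidone ester and the acetate persist, and any lactol chloride or borate is hydrolysed back on work-up.

Step 16
Reactants: 25 racemic acetate
Product: 26 the target constitution as the pair of equilibrating lactol enantiomers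
Conditions: LiOH, THF/H2O, 0 °C; 1 M HCl to pH 2
Reagents that add atoms: none
Why: Saponification of the unhindered primary acetate; the depsidone ester is shielded by two ortho substituents and deactivated by the ring A phenoxide para to its carbonyl-bearing carbon, and acidification recloses the lactol, which should precipitate.

Step 17
Reactants: 26 racemic lactol
Product: 28 CNP0166154.1, the (S)-lactol, via host inclusion crystal 27 (not isolated)
Conditions: TADDOL (1 equiv, the enantiomer that deposits the (S)-lactol), AcOH (cat.), toluene/THF, slurry 45 to 5 °C; filter; wash the cake with cold CH2Cl2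
Reagents that add atoms: none
Why: Proposed new method: in solution the lactol opens and recloses through the achiral ortho-formyl acid (ring–chain tautomerism, speeded by a trace of acid), so its two enantiomers interconvert, while hydrogen bonding of its hydroxyl and carbonyl groups to the chiral diol host should give two diastereomeric inclusion crystals of unequal solubility; the less soluble one is meant to drain the equilibrium, and washing out the host with a solvent that does not dissolve the guest leaves the lactol with its configuration fixed in the solid. The closest known reaction types are the deracemization of epimerizable α-substituted ketones by inclusion crystallization with TADDOL-type hosts and the crystallization of a single anomer from a mutarotating sugar. The (S)-configuration is set by the handedness of the host, both mirror images of which are available.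

**Compound list**

1 | orsellinic acid (2,4-dihydroxy-6-methylbenzoic acid) | Cc1cc(O)cc(O)c1C(=O)O | starting material
2 | allyl 2,4-dihydroxy-6-methylbenzoate | Cc1cc(O)cc(O)c1C(=O)OCC=C | intermediate
3 | allyl 2-hydroxy-4-methoxy-6-methylbenzoate | Cc1cc(OC)cc(O)c1C(=O)OCC=C | intermediate
4 | allyl 2-hydroxy-3-(hydroxymethyl)-4-methoxy-6-methylbenzoate | Cc1cc(OC)c(CO)c(O)c1C(=O)OCC=C | intermediate
5 | allyl 3-formyl-2-hydroxy-4-methoxy-6-methylbenzoate | Cc1cc(OC)c(C=O)c(O)c1C(=O)OCC=C | intermediate
6 | methyl 2,4-dihydroxy-3-methylbenzoate | COC(=O)c1ccc(O)c(C)c1O | starting material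
7 | methyl 2-hydroxy-3-methyl-4-(pivaloyloxy)benzoate | COC(=O)c1ccc(OC(=O)C(C)(C)C)c(C)c1O | intermediate
8 | methyl 2-hydroxy-5-iodo-3-methyl-4-(pivaloyloxy)benzoate | COC(=O)c1cc(I)c(OC(=O)C(C)(C)C)c(C)c1O | intermediate
9 | methyl 5-iodo-2-methoxy-3-methyl-4-(pivaloyloxy)benzoate | COC(=O)c1cc(I)c(OC(=O)C(C)(C)C)c(C)c1OC | intermediate
10 | methyl 3-(bromomethyl)-5-iodo-2-methoxy-4-(pivaloyloxy)benzoate | COC(=O)c1cc(I)c(OC(=O)C(C)(C)C)c(CBr)c1OC | intermediate
11 | methyl 3-(acetoxymethyl)-5-iodo-2-methoxy-4-(pivaloyloxy)benzoate | COC(=O)c1cc(I)c(OC(=O)C(C)(C)C)c(COC(C)=O)c1OC | intermediate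
12 | methyl 3-(acetoxymethyl)-5-(diacetoxy-λ3-iodanyl)-2-methoxy-4-(pivaloyloxy)benzoate | COC(=O)c1cc(I(OC(C)=O)OC(C)=O)c(OC(=O)C(C)(C)C)c(COC(C)=O)c1OC | intermediate
13 | [3-(acetoxymethyl)-4-methoxy-5-(methoxycarbonyl)-2-(pivaloyloxy)phenyl](2,4,6-trimethoxyphenyl)iodonium acetate | COC(=O)c1cc([I+]c2c(OC)cc(OC)cc2OC)c(OC(=O)C(C)(C)C)c(COC(C)=O)c1OC.CC(=O)[O-] | intermediate
14 | allyl 2-[3-(acetoxymethyl)-4-methoxy-5-(methoxycarbonyl)-2-(pivaloyloxy)phenoxy]-3-formyl-4-methoxy-6-methylbenzoate | Cc1cc(OC)c(C=O)c(Oc2cc(C(=O)OC)c(OC)c(COC(C)=O)c2OC(=O)C(C)(C)C)c1C(=O)OCC=C | intermediate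
15 | 2-[3-(acetoxymethyl)-4-methoxy-5-(methoxycarbonyl)-2-(pivaloyloxy)phenoxy]-3-formyl-4-methoxy-6-methylbenzoic acid | Cc1cc(OC)c(C=O)c(Oc2cc(C(=O)OC)c(OC)c(COC(C)=O)c2OC(=O)C(C)(C)C)c1C(=O)O | intermediate
16 | 2-[5-carboxy-2-hydroxy-3-(hydroxymethyl)-4-methoxyphenoxy]-3-formyl-4-methoxy-6-methylbenzoic acid | Cc1cc(OC)c(C=O)c(Oc2cc(C(=O)O)c(OC)c(CO)c2O)c1C(=O)O | intermediate
17 | depsidone (1-Me; 3-OMe; 4-CHO; 2′-CH2OAc; 3′-OMe; 5′–H) with the 4′-carboxyl group as the mixed carboxylic acetic anhydride | Cc1cc(OC)c(C=O)c2c1C(=O)Oc1c(COC(C)=O)c(OC)c(C(=O)OC(C)=O)cc1O2 | intermediate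
18 | depsidone 4′-carboxylic acid (1-Me; 3-OMe; 4-CHO; 2′-CH2OAc; 3′-OMe; 5′–H) | Cc1cc(OC)c(C=O)c2c1C(=O)Oc1c(COC(C)=O)c(OC)c(C(=O)O)cc1O2 | intermediate
19 | vinylene carbonate (1,3-dioxol-2-one) | O=C1OC=CO1 | starting material
20 | isocoumarin-fused depsidone (pyranone from carbon 4′ through C(=O)–O–CH=CH to carbon 5′; 3-OMe; 3′-OMe; 2′-CH2OAc) | Cc1cc(OC)c(C=O)c2c1C(=O)Oc1c(COC(C)=O)c(OC)c3c(c1O2)C=COC3=O | intermediate
21 | secondary ozonide (1,2,4-trioxolane) across the former pyranone C=C bond of 20 | Cc1cc(OC)c(C=O)c2c1C(=O)Oc1c(COC(C)=O)c(OC)c3c(c1O2)C1OOC(O1)OC3=O | intermediate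
22 | depsidone with 5′-CHO and the 4′-carboxyl group as the mixed carboxylic formic anhydride | Cc1cc(OC)c(C=O)c2c1C(=O)Oc1c(COC(C)=O)c(OC)c(C(=O)OC=O)c(C=O)c1O2 | intermediate
23 | depsidone with 5′-CHO and 4′-CO2H (open formyl acid) | Cc1cc(OC)c(C=O)c2c1C(=O)Oc1c(COC(C)=O)c(OC)c(C(=O)O)c(C=O)c1O2 | intermediate
24 | racemic hydroxyphthalide (lactol) with 3-OMe; 3′-OMe; 2′-CH2OAc | Cc1cc(OC)c(C=O)c2c1C(=O)Oc1c(COC(C)=O)c(OC)c3c(c1O2)C(O)OC3=O | intermediate
25 | racemic lactol with 3-OH; 3′-OH; 2′-CH2OAc | Cc1cc(O)c(C=O)c2c1C(=O)Oc1c(COC(C)=O)c(O)c3c(c1O2)C(O)OC3=O | intermediate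
26 | racemic lactol with 3-OH; 3′-OH; 2′-CH2OH (target constitution, both lactol configurations) | Cc1cc(O)c(C=O)c2c1C(=O)Oc1c(CO)c(O)c3c(c1O2)C(O)OC3=O | intermediate
27 | 1:1 inclusion crystal of the (S)-lactol with trans-2,2-dimethyl-α,α,α′,α′-tetraphenyl-1,3-dioxolane-4,5-dimethanol (one enantiomer; host stereocentres left unspecified in the SMILES) | Cc1cc(O)c(C=O)c2c1C(=O)Oc1c(CO)c(O)c3c(c1O2)[C@@H](O)OC3=O.CC1(C)OC(C(O1)C(O)(c2ccccc2)c2ccccc2)C(O)(c2ccccc2)c2ccccc2 | intermediate
28 | CNP0166154.1, the (S)-lactol (1-Me; 3-OH; 4-CHO; 2′-CH2OH; 3′-OH; (S) at the lactol carbon on carbon 5′) | Cc1cc(O)c(C=O)c2c1C(=O)Oc1c(CO)c(O)c3c(c1O2)[C@@H](O)OC3=O | target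

**Step count and risks**

Total: 17 steps. Longest linear sequence: 14 steps (steps 4 to 17, from 6); the ring A branch (steps 1 to 3) joins at step 10.

Step 17 (bears the label). The inclusion crystal may fail to form, both diastereomeric crystals may deposit together, or the lactol may epimerize while the host is washed out. The fallback sets out from 26 and uses known chemistry: preparative chromatography on a chiral stationary phase (amylose tris(3,5-dimethylphenylcarbamate), supercritical CO2 with an aprotic modifier, run cold) separates the two lactol enantiomers. The (S)-fraction is evaporated cold and crystallized at once, which brings the path back at 28. The (R)-fraction is re-equilibrated to 26 with a trace of AcOH in THF and recycled. No new compound arises on this path (F0).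

Step 10. Ligand coupling of the chelated, doubly ortho-substituted phenoxide may be slow, the aryl group may be transferred to acetate instead, or the pivalate may be lost. The fallback sets out from 11: Miyaura borylation (B2pin2, PdCl2(dppf), KOAc, dioxane, 80 °C) would give methyl 3-(acetoxymethyl)-2-methoxy-4-(pivaloyloxy)-5-(4,4,5,5-tetramethyl-1,3,2-dioxaborolan-2-yl)benzoate F1. This is joined to phenol 5 by Chan–Lam–Evans coupling (Cu(OAc)2, pyridine, 4 Å sieves, air, CH2Cl2, rt), an oxidative C–O coupling at copper that accepts ortho-substituted phenols. The path comes back to the route at 14.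

Step 13. Metalation of the flanked 5′–H may be slow, the electron-rich acid may lose CO2 at 110 °C before it is metalated, or the ortho-methoxy aldehyde may bind the catalyst. The fallback sets out from 18 and replaces the annulation by halogenation and cross-coupling. Carboxylate-directed ortho-iodination at room temperature ([Cp*Ir(H2O)3]SO4 cat., N-iodosuccinimide, (CF3)2CHOH) would give the 5′-iodo depsidone acid F2. Stille coupling with tributyl(vinyl)stannane (Pd2(dba)3, AsPh3, CuI, DMF, 50 °C) would give the 5′-vinyl depsidone acid F3. Ozonolysis with Me2S work-up cuts the vinyl group to the aldehyde on carbon 5′, which closes onto the acid, so the path comes back at lactol 24 without passing through 20.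

**Further compounds**

F0 | step 17 | none | none
F1 | step 10 | methyl 3-(acetoxymethyl)-2-methoxy-4-(pivaloyloxy)-5-(4,4,5,5-tetramethyl-1,3,2-dioxaborolan-2-yl)benzoate | COC(=O)c1cc(B2OC(C)(C)C(C)(C)O2)c(OC(=O)C(C)(C)C)c(COC(C)=O)c1OC
F2 | step 13 | 5′-iodo depsidone 4′-carboxylic acid (3-OMe; 4-CHO; 2′-CH2OAc; 3′-OMe) | Cc1cc(OC)c(C=O)c2c1C(=O)Oc1c(COC(C)=O)c(OC)c(C(=O)O)c(I)c1O2
F3 | step 13 | 5′-vinyl depsidone 4′-carboxylic acid (3-OMe; 4-CHO; 2′-CH2OAc; 3′-OMe) | Cc1cc(OC)c(C=O)c2c1C(=O)Oc1c(COC(C)=O)c(OC)c(C(=O)O)c(C=C)c1O2
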